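**Assumptions**
- The SMILES is read as methyl (5E,7Z,12R,14Z)-10-bromo-12-hydroxy-9-oxoprosta-5,7,10,14-tetraenoate. Prostanoid numbering (C1–C20) is used throughout.
- In Step 2 the (R)-configured catalyst is assumed to give (R)-5. I could not derive this sense from first principles. If it is reversed, the (S)-catalyst is used; the configuration can be checked against material from the Step 2 fallback.

## Retrosynthetic overview
1. The usual C7–C8 aldol condensation on a preformed 4-hydroxycyclopentenone is avoided because it favours 7E and needs a separate halogenation.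
2. After O-desilylation, the key step breaks C8–C9 (ring bond) and C6–C7 together. It is a Pd(0) acylpalladation/Stille cascade of an acyclic (E)-α-bromo-enoyl chloride carrying a C12 ethynyl group with an (E)-alkenylstannane. Syn addition fixes 7Z.
3. Br and C9 arrive together in an (E)-selective bromo-HWE on an α-silyloxy aldehyde, so no electrophilic bromination is done in the presence of alkenes.
4. C12 is set by organocatalytic epoxidation of 2-methylene-(Z)-dec-4-enal. This enal comes from commercial (Z)-dec-4-enal and CH2O and already carries C12–C20 with the 14Z alkene.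
5. Ring order: there is one carbocycle, closed in the penultimate step.

## Route

**Step 1**
Reactants: 1 (Z)-dec-4-enal; 2 formaldehyde (37 % aq.)
Product: 3 (4Z)-2-methylidenedec-4-enal
Conditions: pyrrolidine (10 mol %), EtCO2H (10 mol %), i-PrOH, 45 °C, 1–2 h
Reagents that add atoms: formaldehyde, C=O
Why: Organocatalytic Mannich-type α-methylenation (enamine addition to CH2O, then amine β-elimination) gives the 2-substituted acrolein, with a short reaction time to keep the skipped Z-alkene out of conjugation; no stereocentre is formed.

**Step 2**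
Reactants: 3; 4 hydrogen peroxide (35 % aq.)
Product: 5 (2R)-2-[(2Z)-oct-2-en-1-yl]oxirane-2-carbaldehyde
Conditions: (R)-diphenylprolinol methyldiphenylsilyl ether (10 mol %), CH2Cl2, rt
Reagents that add atoms: hydrogen peroxide, OO
Why: Iminium–enamine (diarylprolinol silyl ether) epoxidation of an α-substituted acrolein, in which H2O2 adds to the CH2 terminus and the shielded enamine closes onto O from one face to set quaternary C12 (R), while the unactivated 14Z alkene is inert to H2O2.

**Step 3**
Reactants: 5; 6 dimethyl (1-diazo-2-oxopropyl)phosphonate (Ohira–Bestmann reagent)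
Product: 7 (2S)-2-ethynyl-2-[(2Z)-oct-2-en-1-yl]oxirane
Conditions: K2CO3, MeOH, 0 °C → rt
Reagents that add atoms: Ohira–Bestmann reagent (one carbon), COP(=O)(OC)C(=[N+]=[N-])C(C)=O
Why: Seyferth–Gilbert/Ohira–Bestmann homologation turns CHO into C8≡C7H; C12 has no α-H and no bond to it is broken, so only the CIP label changes (R to S).

**Step 4**
Reactants: 7; 8 water (as aq. KOH)
Product: 9 (2S,4Z)-2-ethynyldec-4-ene-1,2-diol
Conditions: KOH, DMSO–H2O (3:1), 60 °C
Reagents that add atoms: water/hydroxide, O
Why: Base-mediated SN2 epoxide opening occurs only at the unsubstituted CH2 (future C11), so the C12–O bond and configuration are kept, and the aqueous medium at ≤60 °C suppresses retro-Favorskii loss of acetylene.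

**Step 5**
Reactants: 9
Product: 10 (2S,4Z)-2-ethynyl-2-hydroxydec-4-enal
Conditions: SO3·pyridine, DMSO, i-Pr2NEt, CH2Cl2, 0 °C; used crude
Reagents that add atoms: none
Why: Parikh–Doering oxidation takes only the primary alcohol to the aldehyde without glycol cleavage, and the product cannot epimerise because C12 is quaternary.

**Step 6**
Reactants: 10; 11 tert-butyldimethylsilyl triflate
Product: 12 (2S,4Z)-2-[(tert-butyldimethylsilyl)oxy]-2-ethynyldec-4-enal
Conditions: 2,6-lutidine, CH2Cl2, −78 → 0 °C
Reagents that add atoms: TBSOTf, CC(C)(C)[Si](C)(C)OS(=O)(=O)C(F)(F)F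
Why: Silyl triflate O-silylation of the tertiary alcohol works because the aldehyde is non-enolisable; TBS is chosen over TES/TMS so the later (Z)-disposed acid chloride does not collapse to the bromobutenolide.

**Step 7** (reagent preparation)
Reactants: 13 methyl bis(2,2,2-trifluoroethyl)phosphonoacetate; 14 N-bromosuccinimide
Product: 15 methyl 2-bromo-2-[bis(2,2,2-trifluoroethoxy)phosphoryl]acetate
Conditions: NaH, THF, 0 °C; NBS, −78 → 0 °C; chromatography
Reagents that add atoms: NBS, O=C1CCC(=O)N1Br
Why: Electrophilic α-bromination of the stabilised phosphonate carbanion gives the monobromide, which is separated from di- and non-brominated material.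

**Step 8**
Reactants: 12; 15
Product: 16 methyl (2E,4R,6Z)-2-bromo-4-[(tert-butyldimethylsilyl)oxy]-4-ethynyldodeca-2,6-dienoate
Conditions: t-BuOK, 18-crown-6, THF, −78 → −30 °C
Reagents that add atoms: 15, COC(=O)C(Br)P(=O)(OCC(F)(F)F)OCC(F)(F)F
Why: Still–Gennari-type bromo-HWE under kinetic control (electron-poor phosphonate, dissociated K+) places CO2Me (C9) cis to C12, giving the (E)-α-bromoacrylate and installing C10–Br without any Br+ reagent near the alkenes; C12 is untouched.

**Step 9**
Reactants: 16; 8 water (as aq. LiOH)
Product: 17 (2E,4R,6Z)-2-bromo-4-[(tert-butyldimethylsilyl)oxy]-4-ethynyldodeca-2,6-dienoic acid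
Conditions: LiOH, THF–MeOH–H2O, rt; citric acid work-up
Reagents that add atoms: water/hydroxide, O
Why: Saponification is safe because C11–H and Br are syn (no anti-E2 to an ynoate), C11 is neopentyl (no conjugate addition), and the TBS ether blocks lactonisation.

**Step 10** (side chain)
Reactants: 18 methyl hex-5-ynoate; 19 tributyltin hydride
Product: 20 methyl (5E)-6-(tributylstannyl)hex-5-enoate
Conditions: Pd2(dba)3 (0.5 mol %), Cy3P·HBF4 (2 mol %), i-Pr2NEt, CH2Cl2, 0 °C
Reagents that add atoms: Bu3SnH, CCCC[SnH](CCCC)CCCC
Why: Pd-catalysed syn-hydrostannation with a bulky phosphine places Sn on the terminal carbon and gives the (E)-β-stannane that defines the 5E geometry.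

**Step 11**
Reactants: 17; 21 1-chloro-N,N,2-trimethylprop-1-en-1-amine (Ghosez reagent)
Product: 22 (2E,4R,6Z)-2-bromo-4-[(tert-butyldimethylsilyl)oxy]-4-ethynyldodeca-2,6-dienoyl chloride
Conditions: CH2Cl2, 0 °C → rt, 1 h; concentrate under high vacuum; use at once
Reagents that add atoms: Ghosez reagent (Cl), CC(C)=C(Cl)N(C)C
Why: Neutral, HCl-free acid chloride formation with an α-chloroenamine spares the silyl ether, alkyne and alkenes and leaves the double-bond geometry unchanged.

**Step 12** (key step)
Reactants: 22; 20
Product: 23 methyl (5E,7Z)-7-{(2R)-4-bromo-2-[(tert-butyldimethylsilyl)oxy]-2-[(2Z)-oct-2-en-1-yl]-5-oxocyclopent-3-en-1-ylidene}hept-5-enoate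
Conditions: Pd2(dba)3·CHCl3 (5 mol %), P(2-furyl)3 (20 mol %), toluene (0.01 M), 25 °C, dark; 20 (0.95 equiv) by syringe pump over 4 h; aq. KF work-up
Reagents that add atoms: 20, CCCC[Sn](CCCC)(CCCC)/C=C/CCCC(=O)OC
Why: Proposed new method: Pd(0) should insert into the acyl C–Cl bond at rt much faster than into C10–Br; the acyl-Pd, held cis to C12 by the alkene, undergoes 5-exo-dig syn-acylpalladation of the ethynyl group (C8–C9 ring bond; 4-exo closure is impossible without the carbonyl) to give an O-chelated alkenyl-Pd with Pd cis to C9, which couples with 20 with retention at both partners to give 7Z and 5E; slow addition of sub-stoichiometric stannane suppresses direct acyl-Stille ketone formation and coupling at C10–Br of the product, and the absence of CO rules out a second carbonylation; closest known reaction types are cyclic acylpalladation of tethered alkynes (alkenyl/aryl iodide + CO), Pd cyclisation–anion capture of carbamoyl chlorides onto alkynes ending in stannanes or boronic acids, and Stille acylation of acid chlorides.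

**Step 13**
Reactants: 23
Product: 24 bromoclavulone III (target)
Conditions: HF·pyridine, MeCN, 0 °C → rt, plastic vessel, dark
Reagents that add atoms: none
Why: Fluoride-mediated Si–O cleavage under mildly acidic conditions frees the C12 alcohol without breaking C12–O (ionisation would give a destabilised cyclopentadienone-type cation), and the ester, vinyl bromide and 5E,7Z,14Z alkenes survive.

## Compound list
| No. | Name | SMILES | Role |
|---|---|---|---|
| 1 | (Z)-dec-4-enal | CCCCC/C=C\CCC=O | starting material |
| 2 | formaldehyde | C=O | starting material |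
| 3 | (4Z)-2-methylidenedec-4-enal | CCCCC/C=C\CC(=C)C=O | intermediate |
| 4 | hydrogen peroxide | OO | starting material (reagent) |
| 5 | (2R)-2-[(2Z)-oct-2-enyl]oxirane-2-carbaldehyde | CCCCC/C=C\C[C@]1(C=O)CO1 | intermediate |
| 6 | dimethyl (1-diazo-2-oxopropyl)phosphonate | COP(=O)(OC)C(=[N+]=[N-])C(C)=O | starting material (reagent) |
| 7 | (2S)-2-ethynyl-2-[(2Z)-oct-2-enyl]oxirane | CCCCC/C=C\C[C@]1(C#C)CO1 | intermediate |
| 8 | water (aq. KOH / LiOH) | O | starting material (reagent) |
| 9 | (2S,4Z)-2-ethynyldec-4-ene-1,2-diol | CCCCC/C=C\C[C@](O)(C#C)CO | intermediate |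
| 10 | (2S,4Z)-2-ethynyl-2-hydroxydec-4-enal | CCCCC/C=C\C[C@](O)(C#C)C=O | intermediate |
| 11 | TBSOTf | CC(C)(C)[Si](C)(C)OS(=O)(=O)C(F)(F)F | starting material (reagent) |
| 12 | (2S,4Z)-2-(TBSO)-2-ethynyldec-4-enal | CCCCC/C=C\C[C@](O[Si](C)(C)C(C)(C)C)(C#C)C=O | intermediate |
| 13 | methyl bis(2,2,2-trifluoroethyl)phosphonoacetate | COC(=O)CP(=O)(OCC(F)(F)F)OCC(F)(F)F | starting material |
| 14 | N-bromosuccinimide | O=C1CCC(=O)N1Br | starting material (reagent) |
| 15 | methyl bromo[bis(2,2,2-trifluoroethoxy)phosphoryl]acetate | COC(=O)C(Br)P(=O)(OCC(F)(F)F)OCC(F)(F)F | intermediate |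
| 16 | methyl (2E,4R,6Z)-2-bromo-4-(TBSO)-4-ethynyldodeca-2,6-dienoate | CCCCC/C=C\C[C@](O[Si](C)(C)C(C)(C)C)(C#C)/C=C(/Br)C(=O)OC | intermediate |
| 17 | (2E,4R,6Z)-2-bromo-4-(TBSO)-4-ethynyldodeca-2,6-dienoic acid | CCCCC/C=C\C[C@](O[Si](C)(C)C(C)(C)C)(C#C)/C=C(/Br)C(=O)O | intermediate |
| 18 | methyl hex-5-ynoate | C#CCCCC(=O)OC | starting material |
| 19 | tributyltin hydride | CCCC[SnH](CCCC)CCCC | starting material (reagent) |
| 20 | methyl (5E)-6-(tributylstannyl)hex-5-enoate | CCCC[Sn](CCCC)(CCCC)/C=C/CCCC(=O)OC | intermediate |
| 21 | 1-chloro-N,N,2-trimethylprop-1-en-1-amine | CC(C)=C(Cl)N(C)C | starting material (reagent) |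
| 22 | (2E,4R,6Z)-2-bromo-4-(TBSO)-4-ethynyldodeca-2,6-dienoyl chloride | CCCCC/C=C\C[C@](O[Si](C)(C)C(C)(C)C)(C#C)/C=C(/Br)C(=O)Cl | intermediate |
| 23 | 12-O-TBS bromoclavulone III | CCCCC/C=C\C[C@@]1(O[Si](C)(C)C(C)(C)C)C=C(Br)C(=O)/C1=C\C=C\CCCC(=O)OC | intermediate |
| 24 | bromoclavulone III | CCCCC/C=C\C[C@@]1(O)C=C(Br)C(=O)/C1=C\C=C\CCCC(=O)OC | target |

## Step count
- **Total steps:** 13
- **Longest linear sequence:** 11 (Steps 1–6, 8, 9, 11, 12, 13)

## Steps most likely to fail
1. **Step 12 (cascade).**
   - Risks: direct acyl-Stille coupling, Pd insertion into C–Br, and collapse of 22 to the bromobutenolide.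
   - Fallback: form the two C–C bonds separately.
     - Carry out Pt(0)-catalysed syn-diboration of the alkyne at the silylated diol stage.
     - Suzuki-couple the less hindered terminal C7–Bpin with methyl (E)-6-iodohex-5-enoate.
     - After the bromo-HWE, close C8–C9 by intramolecular base-free acylative coupling of the internal C8–Bpin with a thioester (Liebeskind–Srogl type). The same syn logic gives 7Z.
2. **Step 8 (bromo-HWE on a neopentyl aldehyde).**
   - Risks: low conversion or low E-selectivity.
   - Fallback: move the halogenation to the end.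
     - Use the plain Still–Gennari reagent 13 to make the (Z)-enoate and run Steps 9–12 to reach the 10-H dienone.
     - Install Br by nucleophilic epoxidation of the endocyclic enone (t-BuOOH/DBU), then HBr opening at C10 and dehydration.
3. **Step 2 (organocatalytic epoxidation).**
   - Risks: low ee, the wrong sense of induction, or dienamine isomerisation of the skipped diene.
   - Fallback: switch to directed metal catalysis, at a cost of two extra steps.
     - Reduce 3 with DIBAL-H to the allylic alcohol.
     - Carry out Sharpless epoxidation with L-(+)-DET. I expect the (S)-epoxy alcohol, by analogy with (S)-2-methylglycidol and with the 2S products I recall L-(+)-tartrate giving; the drawn face mnemonic as I remember it pointed the other way in my own check, so this sense also needs confirming experimentally.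
     - Re-oxidise under Parikh–Doering conditions to (R)-5.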